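The carbocycle (C1 acyloxy carbon, C2 ketone, C3–C4 oxirane, C5, C6) is cut at C1–C6. Its trans C1–O/C6–C7 pair, with C7 still carrying the one-carbon C14 unit, is the pattern of an isopulegol, so a type I carbonyl-ene closure of a 2-oxygenated citronellal forms the C1–C6 bond, the six-membered ring, both stereocentres and the C7=C14 alkene in one operation. The precursor is (2S,3R)-2-triethylsilyloxy-3,7-dimethyloct-6-enal, from (R)-citronellal by organocatalytic α-oxygenation. Afterwards C2 becomes the ketone, C3=C4 is unveiled and epoxidised under hydroxyl direction, and the isopropenyl group is elaborated by allylic oxidation, Sharpless epoxidation and alkenylchromium addition.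

Key step: step 5

Remarks on the chemistry:
- Locants: ring C1 (acyloxy carbon) to C6; chain C7 (oxirane carbon), C14 (its CH2), C8 (carbonyl), C9=C10, C11 (CMe2OH). The cyclohexyl-ester locants in the names coincide with C1–C6.
- The silyl group is triethylsilyl (TES), so that step 4 can oxidise the bis-silyl ether directly and step 7 can release O2 under mild acid beside the ester.
- Descriptor changes at C2 (13 to 14), C3 (14 to 15), C6 (16 to 17) and C7 (17 to 18) come from CIP priorities only; no centre is inverted.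
- Assumption: 22 is carried on as a mixture of C8 epimers, because C8 becomes a carbonyl in step 17.

Step 1
Reactants: 1 (R)-(+)-citronellal
Product: 3 (2S,3R)-3,7-dimethyl-2-[(phenylamino)oxy]oct-6-en-1-ol, via aminoxy aldehyde 2 (not isolated)
Conditions: PhNO, D-proline (20 mol%), CHCl3, 0 °C; then NaBH4, EtOH, 0 °C
Reagents that add atoms: nitrosobenzene, O=Nc1ccccc1
Why: Enamine-catalysed α-aminoxylation (O-selective nitroso aldol): D-proline should direct the nitroso oxygen to the enamine face that gives 2S under catalyst control, whatever the C3 centre prefers, and in situ borohydride reduction secures aldehyde 2 before it can epimerise.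

Step 2
Reactants: 3 (2S,3R)-3,7-dimethyl-2-[(phenylamino)oxy]oct-6-en-1-ol
Product: 4 (2S,3R)-3,7-dimethyloct-6-ene-1,2-diol
Conditions: Zn dust, AcOH/EtOH, rt
Reagents that add atoms: none
Why: Zinc/acetic acid reductive N–O cleavage frees the secondary hydroxyl and leaves the trisubstituted alkene and both stereocentres untouched.

Step 3
Reactants: 4 (2S,3R)-3,7-dimethyloct-6-ene-1,2-diol
Product: 5 (2S,3R)-3,7-dimethyl-1,2-bis[(triethylsilyl)oxy]oct-6-ene
Conditions: TESCl (2.5 equiv), imidazole, DMAP (cat.), DMF, 0 °C → rt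
Reagents that add atoms: chlorotriethylsilane, CC[Si](Cl)(CC)CC
Why: Silyl ether formation at both hydroxyls; the TES group does not chelate aluminium in step 5, lets the primary ether be oxidised directly in step 4 and is released under mild acid in step 7.

Step 4
Reactants: 5 (2S,3R)-3,7-dimethyl-1,2-bis[(triethylsilyl)oxy]oct-6-ene
Product: 6 (2S,3R)-3,7-dimethyl-2-[(triethylsilyl)oxy]oct-6-enal
Conditions: (COCl)2, DMSO, CH2Cl2, −78 → −40 °C; then Et3N, −78 → 0 °C
Reagents that add atoms: none
Why: Swern oxidation applied to the bis-silyl ether: the chlorosulfonium reagent desilylates and oxidises only the unhindered primary TES ether (a known selective oxidative deprotection), so the α-silyloxy aldehyde should be reached without a separate deprotection, and a cold work-up limits epimerisation at C2.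

Step 5
Reactants: 6 (2S,3R)-3,7-dimethyl-2-[(triethylsilyl)oxy]oct-6-enal
Product: 7 (1S,2S,3R,6S)-3-methyl-6-(prop-1-en-2-yl)-2-[(triethylsilyl)oxy]cyclohexan-1-ol (all four substituents equatorial)
Conditions: MABR (1.2 equiv; from Me3Al + 2 ArOH, ArOH = 4-bromo-2,6-di-tert-butylphenol), CH2Cl2, −78 → −40 °C; 1 M HCl work-up
Reagents that add atoms: none
Why: The bulky, non-chelating aluminium aryloxide binds the aldehyde oxygen and activates C1, which bonds to alkene carbon C6 while a hydrogen of one C7 methyl (the future C14) passes to the carbonyl oxygen through a concerted six-membered ene transition state, leaving the C7=C14 isopropenyl group. The closest known reaction is the Lewis-acid-promoted type I carbonyl-ene cyclisation of citronellal to isopulegol, here run on its 2-silyloxy analogue. The cyclohexane ring is closed in the type I ene mode (carbonyl carbon to the proximal alkene carbon, C7 left exocyclic) through a chair-like array. C1 (S) and C6 (S) are both set by this chair: with the C3 methyl and the C2 silyloxy group equatorial, the aluminium-bound oxygen and the developing isopropenyl group should also sit equatorial, so C1–O ends trans to C6–C7 and trans to C2–O. The step needs diastereoface selection at both the aldehyde and the alkene; the C3 centre from citronellal anchors the chair, the equatorial C2–O bond lies anti to the forming C1–C6 bond, and the size of the Lewis acid disfavours the chair with axial oxygen. A silyl ether that cannot chelate keeps the reagent on the carbonyl oxygen alone, and the absence of a nucleophilic counter-ion should suppress Prins-type capture of a C7 cation.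

Step 6
Reactants: 7 (1S,2S,3R,6S)-3-methyl-6-(prop-1-en-2-yl)-2-[(triethylsilyl)oxy]cyclohexan-1-ol; 8 isovaleryl chloride
Product: 9 (1S,2S,3R,6S)-3-methyl-6-(prop-1-en-2-yl)-2-[(triethylsilyl)oxy]cyclohexyl 3-methylbutanoate
Conditions: pyridine, DMAP (cat.), CH2Cl2, 0 °C → rt
Reagents that add atoms: isovaleryl chloride (8), CC(C)CC(Cl)=O
Why: DMAP-catalysed O-acylation of the only free hydroxyl installs the final C1 ester with retention at C1.

Step 7
Reactants: 9 (1S,2S,3R,6S)-3-methyl-6-(prop-1-en-2-yl)-2-[(triethylsilyl)oxy]cyclohexyl 3-methylbutanoate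
Product: 10 (1S,2S,3R,6S)-2-hydroxy-3-methyl-6-(prop-1-en-2-yl)cyclohexyl 3-methylbutanoate
Conditions: HF·pyridine, pyridine, THF, 0 °C → rt
Reagents that add atoms: none
Why: Fluoride-induced desilylation under buffered, slightly acidic conditions should remove the secondary TES ether without the base-promoted 1,2-acyl shift between O1 and O2.

Step 8
Reactants: 10 (1S,2S,3R,6S)-2-hydroxy-3-methyl-6-(prop-1-en-2-yl)cyclohexyl 3-methylbutanoate
Product: 12 (1S,6S)-3-methyl-2-oxo-6-(prop-1-en-2-yl)cyclohex-3-en-1-yl 3-methylbutanoate, via ketone 11 (not isolated)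
Conditions: IBX (1.2 equiv), DMSO, rt; then IBX (2 equiv), 4-methoxypyridine N-oxide (2 equiv), DMSO, rt
Reagents that add atoms: none
Why: IBX oxidation of the C2 alcohol followed by IBX dehydrogenation of the ketone through its enol (known one-pot alcohol-to-enone chemistry); enolisation should go toward the alkyl-substituted C3 because the electron-withdrawing acyloxy group retards enol formation toward C1, and the C3 stereocentre is erased as planned.

Step 9
Reactants: 12 (1S,6S)-3-methyl-2-oxo-6-(prop-1-en-2-yl)cyclohex-3-en-1-yl 3-methylbutanoate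
Product: 13 (1S,2S,6S)-2-hydroxy-3-methyl-6-(prop-1-en-2-yl)cyclohex-3-en-1-yl 3-methylbutanoate
Conditions: NaBH4, CeCl3·7H2O, MeOH, −78 °C
Reagents that add atoms: none
Why: Luche 1,2-reduction; axial hydride delivery to the half-chair enone (the carvone to cis-carveol pattern) should place the new C2 hydroxyl pseudo-equatorial, cis to the C6 isopropenyl group and trans to the C1 ester, which survives the cold, near-neutral medium.

Step 10
Reactants: 13 (1S,2S,6S)-2-hydroxy-3-methyl-6-(prop-1-en-2-yl)cyclohex-3-en-1-yl 3-methylbutanoate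
Product: 14 (1S,2R,3R,4S,6S)-3,4-epoxy-2-hydroxy-3-methyl-6-(prop-1-en-2-yl)cyclohexyl 3-methylbutanoate (oxirane cis to C2–OH)
Conditions: VO(acac)2 (cat.), t-BuOOH, CH2Cl2, 0 °C → rt
Reagents that add atoms: tert-butyl hydroperoxide, CC(C)(C)OO
Why: Hydroxyl-directed vanadium-catalysed epoxidation delivers oxygen to C3=C4 on the face of the C2 hydroxyl, setting C3 and C4 with the oxirane cis to the C6 substituent, and should ignore the isopropenyl group, which has no allylic hydroxyl.

Step 11
Reactants: 14 (1S,2R,3R,4S,6S)-3,4-epoxy-2-hydroxy-3-methyl-6-(prop-1-en-2-yl)cyclohexyl 3-methylbutanoate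
Product: 15 (1S,3S,4S,6S)-3,4-epoxy-3-methyl-2-oxo-6-(prop-1-en-2-yl)cyclohexyl 3-methylbutanoate
Conditions: Dess–Martin periodinane, NaHCO3, CH2Cl2, rt
Reagents that add atoms: none
Why: Dess–Martin oxidation of the hindered secondary epoxy alcohol to the α,β-epoxy ketone under buffered neutral conditions, which should neither epimerise C1 nor open the oxirane.

Step 12
Reactants: 15 (1S,3S,4S,6S)-3,4-epoxy-3-methyl-2-oxo-6-(prop-1-en-2-yl)cyclohexyl 3-methylbutanoate
Product: 16 (1S,3S,4S,6S)-3,4-epoxy-6-(3-hydroxyprop-1-en-2-yl)-3-methyl-2-oxocyclohexyl 3-methylbutanoate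
Conditions: SeO2 (0.3 equiv), t-BuOOH (3 equiv), CH2Cl2, rt
Reagents that add atoms: selenium dioxide, O=[Se]=O (transfers the oxygen; tert-butyl hydroperoxide, CC(C)(C)OO, is the terminal oxidant)
Why: Selenium dioxide allylic oxidation (ene reaction, then [2,3]-sigmatropic shift) should oxidise the methyl group of the 1,1-disubstituted alkene (C8) in preference to the C6 methine, as known for isopulegol-type isopropenyl groups, and returns the alkene to C7=C14.

Step 13
Reactants: 16 (1S,3S,4S,6S)-3,4-epoxy-6-(3-hydroxyprop-1-en-2-yl)-3-methyl-2-oxocyclohexyl 3-methylbutanoate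
Product: 17 (1S,3S,4S,6R)-3,4-epoxy-6-[(2S)-2-(hydroxymethyl)oxiran-2-yl]-3-methyl-2-oxocyclohexyl 3-methylbutanoate
Conditions: Ti(OiPr)4 (10 mol%), L-(+)-DIPT (12 mol%), t-BuOOH, 4 Å MS, CH2Cl2, −20 °C
Reagents that add atoms: tert-butyl hydroperoxide, CC(C)(C)OO
Why: Sharpless asymmetric epoxidation of the 2-substituted allylic alcohol; the L-(+)-tartrate ligand selects the alkene face that gives the (S)-2-substituted glycidol at C7 (the arrangement that is C7 R in the target), and reagent control should override the neighbouring C6 centre.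

Step 14
Reactants: 17 (1S,3S,4S,6R)-3,4-epoxy-6-[(2S)-2-(hydroxymethyl)oxiran-2-yl]-3-methyl-2-oxocyclohexyl 3-methylbutanoate
Product: 18 (1S,3S,4S,6R)-3,4-epoxy-6-[(2R)-2-formyloxiran-2-yl]-3-methyl-2-oxocyclohexyl 3-methylbutanoate
Conditions: Dess–Martin periodinane, NaHCO3, CH2Cl2, 0 °C → rt
Reagents that add atoms: none
Why: Dess–Martin oxidation of the primary epoxy alcohol gives the α,β-epoxy aldehyde, which has no hydrogen at C7 and so cannot enolise or epimerise.

Step 15
Reactants: 19 2-methylbut-3-yn-2-ol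
Product: 21 (E)-4-iodo-2-methylbut-3-en-2-ol, via vinylstannane 20 (not isolated)
Conditions: Bu3SnH, PdCl2(PPh3)2 (cat.), THF, rt; then I2, CH2Cl2, 0 °C
Reagents that add atoms: iodine, II (tributyltin hydride, CCCC[SnH](CCCC)CCCC, puts tin only into intermediate 20)
Why: Palladium-catalysed syn-hydrostannation should place tin on the terminal carbon, away from the tertiary carbinol, giving the E-stannane, and iododestannylation proceeds with retention of alkene geometry.

Step 16
Reactants: 18 (1S,3S,4S,6R)-3,4-epoxy-6-[(2R)-2-formyloxiran-2-yl]-3-methyl-2-oxocyclohexyl 3-methylbutanoate; 21 (E)-4-iodo-2-methylbut-3-en-2-ol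
Product: 22 (1S,3S,4S,6R)-3,4-epoxy-6-{(2R)-2-[(E)-1,4-dihydroxy-4-methylpent-2-en-1-yl]oxiran-2-yl}-3-methyl-2-oxocyclohexyl 3-methylbutanoate (both C8 epimers)
Conditions: CrCl2 (4 equiv), NiCl2 (cat.), DMSO, rt
Reagents that add atoms: (E)-4-iodo-2-methylbut-3-en-2-ol (21), CC(C)(O)/C=C/I
Why: Nozaki–Hiyama–Kishi coupling: the alkenylchromium(III) reagent should add only to the aldehyde, with retention of the E geometry, while the ketone, ester, both oxiranes and the free tertiary hydroxyl are tolerated.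

Step 17
Reactants: 22 (1S,3S,4S,6R)-3,4-epoxy-6-{(2R)-2-[(E)-1,4-dihydroxy-4-methylpent-2-en-1-yl]oxiran-2-yl}-3-methyl-2-oxocyclohexyl 3-methylbutanoate
Product: 23 (1S,3S,4S,6R)-3,4-epoxy-6-{(2R)-2-[(E)-4-hydroxy-4-methylpent-2-enoyl]oxiran-2-yl}-3-methyl-2-oxocyclohexyl 3-methylbutanoate (CNP0292003.1)
Conditions: Dess–Martin periodinane, NaHCO3, CH2Cl2, 0 °C → rt
Reagents that add atoms: none
Why: Dess–Martin oxidation of the secondary allylic alcohol gives the enone and removes the C8 epimer mixture; the tertiary alcohol cannot be oxidised and the buffered conditions should spare both epoxy ketones and the α-acyloxy ketone.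

Compound list
1 | (R)-(+)-citronellal | O=CC[C@H](C)CCC=C(C)C | starting material
2 | (2S,3R)-3,7-dimethyl-2-[(phenylamino)oxy]oct-6-enal | O=C[C@@H](ONc1ccccc1)[C@H](C)CCC=C(C)C | intermediate (not isolated)
3 | (2S,3R)-3,7-dimethyl-2-[(phenylamino)oxy]oct-6-en-1-ol | OC[C@@H](ONc1ccccc1)[C@H](C)CCC=C(C)C | intermediate
4 | (2S,3R)-3,7-dimethyloct-6-ene-1,2-diol | OC[C@@H](O)[C@H](C)CCC=C(C)C | intermediate
5 | (2S,3R)-3,7-dimethyl-1,2-bis[(triethylsilyl)oxy]oct-6-ene | CC[Si](CC)(CC)OC[C@@H](O[Si](CC)(CC)CC)[C@H](C)CCC=C(C)C | intermediate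
6 | (2S,3R)-3,7-dimethyl-2-[(triethylsilyl)oxy]oct-6-enal | O=C[C@@H](O[Si](CC)(CC)CC)[C@H](C)CCC=C(C)C | intermediate (key-step precursor)
7 | (1S,2S,3R,6S)-3-methyl-6-(prop-1-en-2-yl)-2-[(triethylsilyl)oxy]cyclohexan-1-ol | O[C@@H]1[C@@H](O[Si](CC)(CC)CC)[C@H](C)CC[C@H]1C(C)=C | intermediate (key-step product)
8 | isovaleryl chloride | CC(C)CC(Cl)=O | starting material
9 | (1S,2S,3R,6S)-3-methyl-6-(prop-1-en-2-yl)-2-[(triethylsilyl)oxy]cyclohexyl 3-methylbutanoate | CC(C)CC(=O)O[C@@H]1[C@@H](O[Si](CC)(CC)CC)[C@H](C)CC[C@H]1C(C)=C | intermediate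
10 | (1S,2S,3R,6S)-2-hydroxy-3-methyl-6-(prop-1-en-2-yl)cyclohexyl 3-methylbutanoate | CC(C)CC(=O)O[C@@H]1[C@@H](O)[C@H](C)CC[C@H]1C(C)=C | intermediate
11 | (1S,3R,6S)-3-methyl-2-oxo-6-(prop-1-en-2-yl)cyclohexyl 3-methylbutanoate | CC(C)CC(=O)O[C@@H]1C(=O)[C@H](C)CC[C@H]1C(C)=C | intermediate (not isolated)
12 | (1S,6S)-3-methyl-2-oxo-6-(prop-1-en-2-yl)cyclohex-3-en-1-yl 3-methylbutanoate | CC(C)CC(=O)O[C@@H]1C(=O)C(C)=CC[C@H]1C(C)=C | intermediate
13 | (1S,2S,6S)-2-hydroxy-3-methyl-6-(prop-1-en-2-yl)cyclohex-3-en-1-yl 3-methylbutanoate | CC(C)CC(=O)O[C@@H]1[C@@H](O)C(C)=CC[C@H]1C(C)=C | intermediate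
14 | (1S,2R,3R,4S,6S)-3,4-epoxy-2-hydroxy-3-methyl-6-(prop-1-en-2-yl)cyclohexyl 3-methylbutanoate | CC(C)CC(=O)O[C@@H]1[C@@H](O)[C@@]2(C)O[C@H]2C[C@H]1C(C)=C | intermediate
15 | (1S,3S,4S,6S)-3,4-epoxy-3-methyl-2-oxo-6-(prop-1-en-2-yl)cyclohexyl 3-methylbutanoate | CC(C)CC(=O)O[C@@H]1C(=O)[C@@]2(C)O[C@H]2C[C@H]1C(C)=C | intermediate
16 | (1S,3S,4S,6S)-3,4-epoxy-6-(3-hydroxyprop-1-en-2-yl)-3-methyl-2-oxocyclohexyl 3-methylbutanoate | CC(C)CC(=O)O[C@@H]1C(=O)[C@@]2(C)O[C@H]2C[C@H]1C(=C)CO | intermediate
17 | (1S,3S,4S,6R)-3,4-epoxy-6-[(2S)-2-(hydroxymethyl)oxiran-2-yl]-3-methyl-2-oxocyclohexyl 3-methylbutanoate | CC(C)CC(=O)O[C@@H]1C(=O)[C@@]2(C)O[C@H]2C[C@H]1[C@]1(CO)CO1 | intermediate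
18 | (1S,3S,4S,6R)-3,4-epoxy-6-[(2R)-2-formyloxiran-2-yl]-3-methyl-2-oxocyclohexyl 3-methylbutanoate | CC(C)CC(=O)O[C@@H]1C(=O)[C@@]2(C)O[C@H]2C[C@H]1[C@]1(C=O)CO1 | intermediate
19 | 2-methylbut-3-yn-2-ol | CC(C)(O)C#C | starting material
20 | (E)-2-methyl-4-(tributylstannyl)but-3-en-2-ol | CC(C)(O)/C=C/[Sn](CCCC)(CCCC)CCCC | intermediate (not isolated)
21 | (E)-4-iodo-2-methylbut-3-en-2-ol | CC(C)(O)/C=C/I | intermediate
22 | (1S,3S,4S,6R)-3,4-epoxy-6-{(2R)-2-[(E)-1,4-dihydroxy-4-methylpent-2-en-1-yl]oxiran-2-yl}-3-methyl-2-oxocyclohexyl 3-methylbutanoate, C8 epimers | CC(C)CC(=O)O[C@@H]1C(=O)[C@@]2(C)O[C@H]2C[C@H]1[C@]1(C(O)/C=C/C(C)(C)O)CO1 | intermediate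
23 | (1S,3S,4S,6R)-3,4-epoxy-6-{(2R)-2-[(E)-4-hydroxy-4-methylpent-2-enoyl]oxiran-2-yl}-3-methyl-2-oxocyclohexyl 3-methylbutanoate | CC(C)CC(=O)O[C@@H]1C(=O)[C@@]2(C)O[C@H]2C[C@H]1[C@]1(C(=O)/C=C/C(C)(C)O)CO1 | target

Total step count: 17.
Longest linear sequence: 16 steps (steps 1–14, 16, 17); step 15 is a one-step side branch.

Steps most likely to fail

Step 5 (carbonyl-ene closure). The two chairs (oxygen equatorial or axial at C1) may not be discriminated well enough, or the closure may turn stepwise and cationic and lose the hydrogen-transfer pathway. The fallback sets out from 4 and returns at 10, and it replaces steric control by chelation control. Diol 4 is condensed with 4-methoxybenzaldehyde dimethyl acetal (PPTS, CH2Cl2) to the p-methoxybenzylidene acetal F1. DIBAL-H (CH2Cl2, −78 → 0 °C) opens it at the less hindered oxygen to the secondary PMB ether with free primary hydroxyl, alcohol F2. Dess–Martin oxidation gives the 2-PMB-oxy aldehyde F3. Me2AlCl (2 equiv, CH2Cl2, −78 °C) should then hold the aldehyde and ether oxygens in a five-membered chelate that fits the same all-equatorial chair and give the cyclohexanol F4. Acylation with 8 (pyridine, DMAP) gives the isovalerate F5, and DDQ (CH2Cl2, pH 7 buffer) removes the PMB group to give 10.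

Step 8 (oxidation and dehydrogenation). Enolisation may go toward C1 instead of C3, so that regiocontrol is lost, or a second dehydrogenation may lead on toward a phenol. The fallback sets out from 10 and returns at 12. Alcohol 10 is oxidised with Dess–Martin periodinane and ketone 11 is isolated. Soft enolisation under equilibrating conditions (TMSOTf, Et3N, CH2Cl2, 0 °C) should give the more substituted C2=C3 trimethylsilyl enol ether F6, whose constitution can be checked before the oxidation. Saegusa–Ito oxidation (Pd(OAc)2, MeCN, rt) then gives 12. This separates the regiochemical decision from the oxidation and uses an oxidant that cannot dehydrogenate a second time.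

Step 12 (allylic oxidation). Conversion may be low, the allylic alcohol may be over-oxidised to the enal, or the C6 methine may be attacked instead. The fallback sets out from 15 and returns at 16. Ene-type allylic chlorination of the isopropenyl group with hypochlorous acid (Ca(OCl)2, solid CO2, CH2Cl2/H2O, 0 °C), as used on carvone, should give the allylic chloride F7. Displacement with sodium formate (Bu4NI cat., DMF, rt) gives the formate F8. Brief methanolysis (KHCO3, MeOH, 0 °C) should cleave the formate faster than the isovalerate and give 16.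

Further compounds
F1 | step 5 | (4S)-2-(4-methoxyphenyl)-4-[(2R)-6-methylhept-5-en-2-yl]-1,3-dioxolane (acetal epimers) | COc1ccc(cc1)C1OC[C@@H](O1)[C@H](C)CCC=C(C)C
F2 | step 5 | (2S,3R)-2-[(4-methoxybenzyl)oxy]-3,7-dimethyloct-6-en-1-ol | OC[C@@H](OCc1ccc(OC)cc1)[C@H](C)CCC=C(C)C
F3 | step 5 | (2S,3R)-2-[(4-methoxybenzyl)oxy]-3,7-dimethyloct-6-enal | O=C[C@@H](OCc1ccc(OC)cc1)[C@H](C)CCC=C(C)C
F4 | step 5 | (1S,2S,3R,6S)-2-[(4-methoxybenzyl)oxy]-3-methyl-6-(prop-1-en-2-yl)cyclohexan-1-ol | O[C@@H]1[C@@H](OCc2ccc(OC)cc2)[C@H](C)CC[C@H]1C(C)=C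
F5 | step 5 | (1S,2S,3R,6S)-2-[(4-methoxybenzyl)oxy]-3-methyl-6-(prop-1-en-2-yl)cyclohexyl 3-methylbutanoate | CC(C)CC(=O)O[C@@H]1[C@@H](OCc2ccc(OC)cc2)[C@H](C)CC[C@H]1C(C)=C
F6 | step 8 | (1S,6S)-3-methyl-6-(prop-1-en-2-yl)-2-[(trimethylsilyl)oxy]cyclohex-2-en-1-yl 3-methylbutanoate | CC(C)CC(=O)O[C@@H]1C(O[Si](C)(C)C)=C(C)CC[C@H]1C(C)=C
F7 | step 12 | (1S,3S,4S,6S)-6-(3-chloroprop-1-en-2-yl)-3,4-epoxy-3-methyl-2-oxocyclohexyl 3-methylbutanoate | CC(C)CC(=O)O[C@@H]1C(=O)[C@@]2(C)O[C@H]2C[C@H]1C(=C)CCl
F8 | step 12 | (1S,3S,4S,6S)-3,4-epoxy-6-[3-(formyloxy)prop-1-en-2-yl]-3-methyl-2-oxocyclohexyl 3-methylbutanoate | CC(C)CC(=O)O[C@@H]1C(=O)[C@@]2(C)O[C@H]2C[C@H]1C(=C)COC=O
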